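## Structural features

The target has four rings. A resorcinol ring A is fused to a cyclohexanone ring B, giving a 3,4-dihydronaphthalen-1(2H)-one. A second resorcinol ring C is attached to C4 through a ketone carbonyl, and a 4-hydroxy-2-pyranone ring D hangs on ring C through one methylene group ortho to that carbonyl. The only stereocentres are C3 (tertiary carbinol bearing the methyl group) and C4 (methine bearing the aroyl group); they are adjacent, with hydroxyl and aroyl cis, (3R,4S). The C3 hydroxyl is β to both ketones, to C1 through C2 and to the aroyl carbonyl through C4, so loss of water is easy under acid or base and ends irreversibly in a naphthol. Retro-aldol cleavage of C3–C4 and epimerisation of the doubly activated C4–H are the other base-triggered ways out. The aroyl carbonyl lies between two ortho substituents of ring C and is shielded, and the hydroxypyranone is a vinylogous acid that is best carried protected. The real difficulty is to set the cis C3/C4 ketol in absolute terms and keep it masked through every basic step. The route uses the 1,3-relationship between the C3 oxygen and the C4 acyl carbon, which is the retron of a 2-isoxazoline fused across C3–C4 of ring B; the two ortho substituents of ring C are what make the required aryl nitrile oxide persistent.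

## Logic of the disconnections

**30 to 29.** The five O–CH2Ph bonds of 29 (four aryl ethers and the enol ether on ring D) are cut last. Capping every acidic hydroxyl until the end removes phenoxide and pyranone-olate chemistry from all earlier steps and keeps the intermediates chromatographable. The forward step must be a neutral cleavage that leaves two aryl ketones, the pyranone double bonds and the ketol alone.

**29 to 28.** The C1 carbonyl of 29 is taken back to the secondary carbinol of 28. With C1 at the alcohol level the C3 hydroxyl is β to only one ketone and an elimination cannot end in a naphthol, so the ketone is introduced as late as possible. The forward step must oxidise a secondary benzylic alcohol beside a tertiary one without conditions that epimerise C4.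

**28 to 26 to 25.** In 28 the C3 oxygen and the aroyl carbon are rejoined through nitrogen (the reverse of an N–O cleavage), giving the ring-fused isoxazoline of 26; the C1 oxygen is then re-silylated to give 25. The heterocycle hides both the tertiary alcohol and the ketone, holds C4 in a cis ring fusion and is indifferent to base. The forward demands are a reductive N–O cleavage followed by hydrolysis of a hindered imine, and a fluoride desilylation placed before that cleavage.

**25 to 22 to 18 + 19, and 18 to 17.** Ring D of 25 is cut at its lactone C–O bond and at the bond between the ring carbon that carries the benzylic CH2 and its ring neighbour. This leads through 22 to the four-carbon block 19 and the acyl donor 18, one functional-group exchange away from the ester 17. The whole ring is thereby reduced to a commercial building block and an arylacetic ester that can ride through the cycloaddition unchanged. The forward C–C bond formation needs a dienolate in the presence of an acidic ArCH2 group and of the isoxazoline C4–H. This is why the acyl donor is a Weinreb amide (no over-addition, product held as a chelate) and why C1 stays a silyl ether (a C1 ketone would expel the C3 oxygen under base).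

**17 to 9 + 16.** The C4–C(=N) and C3–O bonds of 17 are cut together. This removes the isoxazoline ring, both stereocentres and all of ring C with its ester arm in one operation, leaving the planar alkene 9 and the dipole 16. The forward step must put oxygen on C3 and carbon on C4, choose one face of ring B under the influence of C1 alone, and use a dipole that lives long enough to meet a trisubstituted alkene.

**9 to 8 to 7 to 4 + 5 to 3 to 1.** The C3=C4 bond of 9 is opened to the two terminal alkenes of 8, the silyl ether goes back to the alcohol 7, the C1–C2 bond of 7 is cut to the aldehyde 4 and the allyl donor 5, the vinyl–aryl bond of 4 leads to the bromide 3, and the formyl–aryl bond of 3 to 1. Each cut is a standard C–C disconnection, and the single stereocentre comes from one catalytic allylation. That allylation has to cope with an aldehyde flanked by two ortho substituents. The vinyl group must be in place before the methallyl chain, because an aryl–palladium intermediate ortho to that chain would cyclise onto it.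

**16 to 14 to 13 to 11 to 10.** The dipole 16 is traced through the oxime 14 to the aldehyde 13, whose formyl–aryl bond is cut to 11, the bis-benzyl ether of 10. The ring substitution pattern of ring C is thus bought, and only one carbon is added. The formylation must go ortho to the acetate arm, and the oxime must be dehydrogenated without halogenating the electron-rich ring.

## Other disconnections considered

**Alternative 1:** The cut runs through C3–C4 and C1–C2, dividing ring B between the deoxybenzoin ester A1 and the chiral acetoacetate acetal A2. In the forward key step the lithium enolate of A1 (at the future C4) adds in conjugate fashion to the methyl-bearing carbon of A2 on the face away from the tert-butyl group. The resulting enolate then closes onto the benzoate in a Dieckmann step and gives the tricycle A3.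
- In favour: ring B and two C–C bonds arise in one operation; the absolute configuration at C3 comes from a chiral-pool acetal and needs no chiral catalyst; the tertiary alcohol arrives protected; C1 is formed directly at the ketone level. On these points it equals or betters the chosen plan, which carries a sacrificial C1 carbinol and oxidises it later.
- Against: conjugate addition of a stabilised, hindered enolate to a β,β-disubstituted acceptor to form a quaternary carbon is reversible and slow. C4 is set in an ionic step and stays α to a carbonyl, so the cis relationship is under thermodynamic rather than geometric control, whereas the cycloaddition fixes it by suprafaciality.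
- The endgame is heavier: the extra carboxyl carbon at C2 must be removed, the acetal must be cleaved with acid on a dehydration-prone ketol, and the whole CH2–pyranone arm has to be attached to the di-ortho-substituted bromide of A3 next to an epimerisable centre.
- Step economy: comparable or better up to ring B, worse afterwards.

**Alternative 2:** Ring C is excised as an aryne by cutting the C(=O)–aryl and aryl–CH2 bonds, leaving the β-keto pyranone A4 and the silyl triflate A5. In the forward key step fluoride releases the aryne A6, the enolate of A4 adds to it, the aryl anion closes onto the ketone, and the four-membered alkoxide fragments to the fully protected target A7.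
- In favour: it is the most convergent of the four plans; the pyranone is already in place, so only deprotection remains (better endgame economy than the chosen plan); the known bias of a 3-alkoxy aryne places the acyl group next to the ether, as the target requires.
- Against: A4 has three acidic sites (C2–H2, C4–H and the CH2 between ketone and pyranone) and a β-silyloxy group. Fluoride or carbonate can therefore epimerise C4, expel the C3 oxygen on the way to a naphthol, strip the silyl ether, or arylate the wrong enolate. The aryl anion must also attack a ketone next to a tertiary centre.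
- The step creates no stereocentre, so both centres must be made earlier and then survive basic conditions; the chosen plan makes them in the key step under neutral thermal conditions.
- Step economy: shorter after the key step, but A4 needs its own long synthesis with the fragile ketol exposed early.

**Alternative 3:** The cut is C1–C2, leading to the epoxy dithiane A8. In the forward key step the lithiated dithiane attacks the epoxide CH2 intramolecularly, closes ring B and gives the tertiary alcohol A9.
- In favour: dithiane–epoxide coupling is robust anion chemistry; C1 arrives masked at the ketone oxidation level (better than a sacrificial carbinol); the C3 configuration is transferred stereospecifically from the epoxide, so there is no regiochemical question of the cycloaddition kind. In certainty at C3 it equals or betters the chosen plan.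
- Against: the six-membered closure at CH2 competes with five-membered closure at the fully substituted epoxide carbon (sterically blocked, but the geometrically easier path). An alkyllithium base meets four benzyl ethers prone to benzylic metalation. The C3/C4 relationship and the carbinol on ring C must be built separately beforehand.
- After the key step the dithiane must still be removed from an electron-rich arene, the side-chain carbinol oxidised, and the two-carbon arm oxidised and turned into ring D.
- Step economy: the longest of the four plans, with two stereocentres made in separate operations against one in the chosen plan.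

Key step: step 10

Remarks on the chemistry:
- Ring atoms of the bicyclic core carry the locants C1–C8a of the target throughout.
- (R)-TRIP [(R)-3,3'-bis(2,4,6-triisopropylphenyl)-1,1'-binaphthyl-2,2'-diyl hydrogen phosphate] is assumed to give the (R)-carbinol with aldehyde 4, as with simple aryl aldehydes; if the sense were reversed the antipodal catalyst would be used with no other change.
- The structures of 9, 16 and 17 were checked against the target and found consistent. C1 of 9 is (R) and 17 is (1R,3R,4R). The C4 descriptor changes from R (17–27) to S (28–30) only because C=O outranks C=N in the CIP rules, not through inversion.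
- Two changes of sequence were made for safety: the vinyl group is installed before the methallyl chain (steps 2 and 3), and the isoxazoline is opened before C1 is oxidised (steps 15 and 16).

## Steps

Step 1
Reactants: 1 1-bromo-3,5-bis(benzyloxy)benzene
Product: 3 2,4-bis(benzyloxy)-6-bromobenzaldehyde, via aryl iminium chloride 2 (not isolated)
Conditions: POCl3, DMF, 0 → 90 °C; then aq. NaOAc, rt
Reagents that add atoms: N,N-dimethylformamide CN(C)C=O; water O
Why: Vilsmeier–Haack formylation; the site between bromine and one ether is para to the other ether and less crowded than the site between the two ethers, so the 2,4-dialkoxy-6-bromo aldehyde should dominate, and aryl benzyl ethers tolerate the reagent.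

Step 2
Reactants: 3 2,4-bis(benzyloxy)-6-bromobenzaldehyde
Product: 4 2,4-bis(benzyloxy)-6-vinylbenzaldehyde
Conditions: CH2=CHBF3K, PdCl2(dppf)·CH2Cl2 (3 mol%), Cs2CO3, THF/H2O 9:1, 70 °C
Reagents that add atoms: potassium vinyltrifluoroborate [K+].C=C[B-](F)(F)F
Why: Suzuki–Miyaura coupling of an aryl bromide activated by the ortho formyl group. The vinyl group is introduced before the methallyl chain on purpose, because an aryl–palladium species ortho to a 3-methylbut-3-enyl chain would be diverted into 5-exo Heck cyclisation.

Step 3
Reactants: 4 2,4-bis(benzyloxy)-6-vinylbenzaldehyde; 5 2-methylallylboronic acid pinacol ester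
Product: 7 (R)-1-[2,4-bis(benzyloxy)-6-vinylphenyl]-3-methylbut-3-en-1-ol, via pinacol borate ester 6 (not isolated)
Conditions: 5 (1.5 equiv), (R)-TRIP (5 mol%), 4 Å MS, PhMe, −30 °C; then aq. NaHCO3
Reagents that add atoms: none
Why: Chiral phosphoric acid-catalysed allylboration through a chair-like six-membered transition state in which the acid is hydrogen-bonded to a boronate oxygen; the catalyst enantiomer selects the aldehyde face and sets C1 as (R). The borate ester 6 is cleaved on aqueous work-up.

Step 4
Reactants: 7 (R)-1-[2,4-bis(benzyloxy)-6-vinylphenyl]-3-methylbut-3-en-1-ol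
Product: 8 (R)-tert-butyl{1-[2,4-bis(benzyloxy)-6-vinylphenyl]-3-methylbut-3-enyloxy}dimethylsilane
Conditions: TBSOTf, 2,6-lutidine, CH2Cl2, −78 → 0 °C
Reagents that add atoms: tert-butyldimethylsilyl trifluoromethanesulfonate CC(C)(C)[Si](C)(C)OS(=O)(=O)C(F)(F)F
Why: Silylation of a hindered secondary benzylic alcohol with the silyl triflate under buffered conditions; the silyl ether blocks dehydration toward a naphthalene and later shields one face of ring B. C1 is not touched.

Step 5
Reactants: 8 (R)-tert-butyl{1-[2,4-bis(benzyloxy)-6-vinylphenyl]-3-methylbut-3-enyloxy}dimethylsilane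
Product: 9 (R)-6,8-bis(benzyloxy)-1-(tert-butyldimethylsilyloxy)-3-methyl-1,2-dihydronaphthalene
Conditions: second-generation Grubbs catalyst RuCl2(=CHPh)(PCy3)(1,3-dimesitylimidazolidin-2-ylidene) (5 mol%), CH2Cl2, 40 °C; filtration through Et3N-washed silica
Reagents that add atoms: none
Why: Ring-closing metathesis of a styrene with a 1,1-disubstituted alkene closes the six-membered ring and gives the trisubstituted C3=C4 alkene, driven by loss of ethene. Compound 9 is acid-sensitive (loss of silanol would aromatise it), hence the base-washed silica.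

Step 6
Reactants: 10 methyl 3,5-dihydroxyphenylacetate
Product: 11 methyl 3,5-bis(benzyloxy)phenylacetate
Conditions: BnBr, K2CO3, acetone, 56 °C
Reagents that add atoms: benzyl bromide BrCc1ccccc1
Why: Williamson etherification of both phenols; carbonate is too weak a base to enolise the arylacetate.

Step 7
Reactants: 11 methyl 3,5-bis(benzyloxy)phenylacetate
Product: 13 methyl 2-[3,5-bis(benzyloxy)-2-formylphenyl]acetate, via aryl iminium chloride 12 (not isolated)
Conditions: POCl3, DMF, 0 → 60 °C; then aq. NaOAc, rt
Reagents that add atoms: N,N-dimethylformamide CN(C)C=O; water O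
Why: Vilsmeier–Haack formylation ortho to the acetate arm and para to one ether, the usual site for 3,5-dialkoxy alkylbenzenes; the ester is inert to the chloroiminium reagent.

Step 8
Reactants: 13 methyl 2-[3,5-bis(benzyloxy)-2-formylphenyl]acetate
Product: 14 methyl 2-{3,5-bis(benzyloxy)-2-[(E)-(hydroxyimino)methyl]phenyl}acetate
Conditions: NH2OH·HCl, NaOAc, MeOH/THF, 0 °C → rt
Reagents that add atoms: hydroxylamine hydrochloride Cl.NO
Why: Condensation of the aldehyde with hydroxylamine under acetate buffer; it is kept at or below room temperature so that the oxime nitrogen does not acylate onto the neighbouring ester.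

Step 9
Reactants: 14 methyl 2-{3,5-bis(benzyloxy)-2-[(E)-(hydroxyimino)methyl]phenyl}acetate
Product: 16 2,4-bis(benzyloxy)-6-(2-methoxy-2-oxoethyl)benzonitrile oxide, via hydroximoyl chloride 15 (not isolated)
Conditions: NCS (1.0 equiv), DMF, 0 °C → rt; then Et3N, Et2O, 0 °C; cold aqueous wash, used at once as a solution
Reagents that add atoms: none
Why: Chlorination of the aldoxime C–H with one equivalent of N-chlorosuccinimide followed by dehydrochlorination (the classical hydroximoyl chloride route); the limited reagent and low temperature are meant to keep the electron-rich ring from being chlorinated. With both ortho positions occupied, dimerisation to the furoxan is slow and 16 can be handled as a cold solution.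

Step 10
Reactants: 9 (R)-6,8-bis(benzyloxy)-1-(tert-butyldimethylsilyloxy)-3-methyl-1,2-dihydronaphthalene; 16 2,4-bis(benzyloxy)-6-(2-methoxy-2-oxoethyl)benzonitrile oxide
Product: 17 cis-fused isoxazoline methyl ester, (1R,3R,4R) by tetralin locants: ring oxygen on C3, C=N carbon on C4 and bearing the 2,4-bis(benzyloxy)-6-(2-methoxy-2-oxoethyl)phenyl group, C1 silyloxy group trans to both new bonds
Conditions: 16 (1.5 equiv), PhMe, 75 °C, dark
Reagents that add atoms: none
Why: Concerted, asynchronous [π4s+π2s] 1,3-dipolar cycloaddition of the nitrile oxide across C3=C4; the closest known reaction type is the nitrile oxide–alkene cycloaddition to trisubstituted and cyclic styrene-type alkenes used as a masked aldol. The one new ring, the 2-isoxazoline, closes in the cycloaddition itself, both σ-bonds forming on one face of the alkene, so it is cis-fused to ring B. The C3/C4 relationship is therefore fixed as cis by suprafaciality, whatever the facial outcome. The absolute sense is relayed from C1: peri strain with the C8 benzyloxy group holds the C1 silyloxy group pseudoaxial, where it blocks the syn face at C3, so the dipole should add anti to it and give the (1R,3R,4R) adduct; the syn adduct is a diastereomer and separable. Regiochemistry (oxygen to C3, carbon to C4) is the selectivity the step needs most; it rests on the fully substituted C3 being unable to accept the carbon terminus, which carries a di-ortho-substituted aryl group, a steric preference that has to override the electronic bias of a styrene. Chemoselectivity against furoxan formation comes from the same two ortho substituents, which make 16 persistent enough to be heated with a sluggish alkene. The neutral conditions leave the acid-sensitive C1 silyl ether and the ester untouched.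

Step 11
Reactants: 17 cis-fused isoxazoline methyl ester
Product: 18 isoxazoline Weinreb amide (CH2CO2Me of 17 replaced by CH2C(=O)N(OMe)Me)
Conditions: MeNH(OMe)·HCl, i-PrMgCl, THF, −20 → 0 °C
Reagents that add atoms: N,O-dimethylhydroxylamine hydrochloride Cl.CNOC
Why: Aminolysis of the methyl ester by the magnesium amide of N,O-dimethylhydroxylamine at low temperature; it turns the weakly electrophilic, more acidic arylacetate into an acyl donor that stops at the ketone stage. Isoxazoline, silyl ether and benzyl ethers are inert.

Step 12
Reactants: 18 isoxazoline Weinreb amide; 19 2,2,6-trimethyl-4H-1,3-dioxin-4-one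
Product: 22 keto-dioxinone (ArCH2C(=O)CH2 attached to C6 of the 2,2-dimethyl-4H-1,3-dioxin-4-one; Ar = isoxazoline-bearing ring), via lithium dienolate 20 (not isolated), via lithium hemiaminal adduct 21 (not isolated)
Conditions: 19 (3 equiv), LiN(SiMe3)2 (3 equiv), THF, −78 °C; then 18, −78 → −40 °C; aq. NH4Cl
Reagents that add atoms: none
Why: Vinylogous Claisen-type γ-acylation of the dioxinone lithium dienolate by a Weinreb amide; the chelated adduct 21 persists until the quench, so neither over-addition nor enolisation of the product ketone can occur. The dienolate is pre-formed and free of excess amide base to spare the C4–H of the isoxazoline.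

Step 13
Reactants: 22 keto-dioxinone
Product: 25 isoxazoline carrying the (4-benzyloxy-2-oxo-2H-pyran-6-yl)methyl arm (C1 silyl ether), via acylketene 23 (not isolated), via hydroxypyranone 24 (not isolated)
Conditions: PhMe, 110 °C; then 0 °C → rt, BnOH, PPh3, DIAD
Reagents that add atoms: benzyl alcohol OCc1ccccc1
Why: Thermal retro-[4+2] loss of acetone gives the acylketene, which is captured by the enol oxygen of the δ-ketone to close the 4-hydroxy-2-pyranone (the standard dioxinone-to-pyranone conversion). Mitsunobu alkylation of the acidic 4-OH with benzyl alcohol then protects it under neutral conditions.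

Step 14
Reactants: 25 benzyloxypyranone isoxazoline silyl ether
Product: 26 benzyloxypyranone isoxazoline with free C1 hydroxyl, (1R,3R,4R)
Conditions: Bu4NF, AcOH, THF, 0 °C → rt
Reagents that add atoms: none
Why: Fluoride cleavage of the silyl ether, buffered with acetic acid; the ketol is still masked as the base-stable isoxazoline, so the basic fluoride cannot trigger retro-aldol cleavage.

Step 15
Reactants: 26 benzyloxypyranone isoxazoline with free C1 hydroxyl
Product: 28 (1R,3R,4S)-1,3-dihydroxy ketone (C1 carbinol analogue of penta-O-benzyl target), via hydroxy ketimine 27 (not isolated)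
Conditions: Mo(CO)6 (1.2 equiv), MeCN/H2O 10:1, 80 °C
Reagents that add atoms: water O
Why: Reductive N–O cleavage by Mo(CO)6 gives the β-hydroxy ketimine 27, which is hydrolysed in the wet medium to the ketone; no bond to C3 or C4 is broken, so the cis relationship is kept. The step is run while C1 is still a carbinol, so that an accidental loss of water at C3 cannot end in a naphthol.

Step 16
Reactants: 28 (1R,3R,4S)-1,3-dihydroxy ketone
Product: 29 penta-O-benzyl target, (3R,4S)
Conditions: Dess–Martin periodinane, NaHCO3, CH2Cl2, 0 °C → rt
Reagents that add atoms: none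
Why: Dess–Martin oxidation of the secondary benzylic alcohol under bicarbonate buffer; the tertiary C3 alcohol is inert and the mild, nearly neutral medium spares the ketol and the epimerisable C4–H. The sacrificial C1 stereocentre disappears here.

Step 17
Reactants: 29 penta-O-benzyl target
Product: 30 (3R,4S)-4-{2,4-dihydroxy-6-[(4-hydroxy-2-oxo-2H-pyran-6-yl)methyl]benzoyl}-3,6,8-trihydroxy-3-methyl-3,4-dihydronaphthalen-1(2H)-one
Conditions: H2 (1 atm), 10% Pd/C, EtOAc/THF, rt
Reagents that add atoms: none
Why: Hydrogenolysis of four aryl benzyl ethers and the pyranone enol benzyl ether under neutral conditions at room temperature; the aryl ketones, once their ortho phenols are free, are hydrogen-bonded and slow to reduce. The reaction is stopped as soon as debenzylation is complete.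

## Compound list

1 | 1-bromo-3,5-bis(benzyloxy)benzene | Brc1cc(OCc2ccccc2)cc(OCc2ccccc2)c1 | starting material
2 | N-[2,4-bis(benzyloxy)-6-bromobenzylidene]-N-methylmethanaminium chloride | C[N+](C)=Cc1c(Br)cc(OCc2ccccc2)cc1OCc1ccccc1.[Cl-] | intermediate (not isolated)
3 | 2,4-bis(benzyloxy)-6-bromobenzaldehyde | O=Cc1c(Br)cc(OCc2ccccc2)cc1OCc1ccccc1 | intermediate
4 | 2,4-bis(benzyloxy)-6-vinylbenzaldehyde | O=Cc1c(C=C)cc(OCc2ccccc2)cc1OCc1ccccc1 | intermediate
5 | 2-methylallylboronic acid pinacol ester | CC(=C)CB1OC(C)(C)C(C)(C)O1 | starting material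
6 | pinacol borate ester of 7, (R) | CC(=C)C[C@@H](OB1OC(C)(C)C(C)(C)O1)c1c(C=C)cc(OCc2ccccc2)cc1OCc1ccccc1 | intermediate (not isolated)
7 | (R)-1-[2,4-bis(benzyloxy)-6-vinylphenyl]-3-methylbut-3-en-1-ol | CC(=C)C[C@@H](O)c1c(C=C)cc(OCc2ccccc2)cc1OCc1ccccc1 | intermediate
8 | (R)-tert-butyl{1-[2,4-bis(benzyloxy)-6-vinylphenyl]-3-methylbut-3-enyloxy}dimethylsilane | CC(=C)C[C@@H](O[Si](C)(C)C(C)(C)C)c1c(C=C)cc(OCc2ccccc2)cc1OCc1ccccc1 | intermediate
9 | (R)-6,8-bis(benzyloxy)-1-(tert-butyldimethylsilyloxy)-3-methyl-1,2-dihydronaphthalene | CC1=Cc2cc(OCc3ccccc3)cc(OCc3ccccc3)c2[C@H](O[Si](C)(C)C(C)(C)C)C1 | intermediate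
10 | methyl 3,5-dihydroxyphenylacetate | COC(=O)Cc1cc(O)cc(O)c1 | starting material
11 | methyl 3,5-bis(benzyloxy)phenylacetate | COC(=O)Cc1cc(OCc2ccccc2)cc(OCc2ccccc2)c1 | intermediate
12 | N-[2,4-bis(benzyloxy)-6-(2-methoxy-2-oxoethyl)benzylidene]-N-methylmethanaminium chloride | COC(=O)Cc1cc(OCc2ccccc2)cc(OCc2ccccc2)c1C=[N+](C)C.[Cl-] | intermediate (not isolated)
13 | methyl 2-[3,5-bis(benzyloxy)-2-formylphenyl]acetate | COC(=O)Cc1cc(OCc2ccccc2)cc(OCc2ccccc2)c1C=O | intermediate
14 | methyl 2-{3,5-bis(benzyloxy)-2-[(E)-(hydroxyimino)methyl]phenyl}acetate | COC(=O)Cc1cc(OCc2ccccc2)cc(OCc2ccccc2)c1/C=N/O | intermediate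
15 | methyl 2-{3,5-bis(benzyloxy)-2-[chloro(hydroxyimino)methyl]phenyl}acetate | COC(=O)Cc1cc(OCc2ccccc2)cc(OCc2ccccc2)c1C(Cl)=NO | intermediate (not isolated)
16 | 2,4-bis(benzyloxy)-6-(2-methoxy-2-oxoethyl)benzonitrile oxide | COC(=O)Cc1cc(OCc2ccccc2)cc(OCc2ccccc2)c1C#[N+][O-] | intermediate
17 | cis-fused isoxazoline methyl ester, (1R,3R,4R): 2-isoxazoline across C3–C4 of 6,8-bis(benzyloxy)-1-(tert-butyldimethylsilyloxy)-3-methyltetralin, O on C3, C=N carbon on C4 bearing the 2,4-bis(benzyloxy)-6-(2-methoxy-2-oxoethyl)phenyl group | C[C@@]1(ON=C3c4c(OCc5ccccc5)cc(OCc5ccccc5)cc4CC(=O)OC)C[C@@H](O[Si](C)(C)C(C)(C)C)c2c(OCc5ccccc5)cc(OCc5ccccc5)cc2[C@@H]13 | intermediate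
18 | isoxazoline Weinreb amide (N-methoxy-N-methyl amide of 17) | C[C@@]1(ON=C3c4c(OCc5ccccc5)cc(OCc5ccccc5)cc4CC(=O)N(C)OC)C[C@@H](O[Si](C)(C)C(C)(C)C)c2c(OCc5ccccc5)cc(OCc5ccccc5)cc2[C@@H]13 | intermediate
19 | 2,2,6-trimethyl-4H-1,3-dioxin-4-one | CC1=CC(=O)OC(C)(C)O1 | starting material
20 | lithium 2,2-dimethyl-6-methylene-6H-1,3-dioxin-4-olate | [Li+].C=C1C=C([O-])OC(C)(C)O1 | intermediate (not isolated)
21 | lithium hemiaminal adduct of 18 and 20 (configuration at the new carbon undefined) | C[C@@]1(ON=C3c4c(OCc5ccccc5)cc(OCc5ccccc5)cc4CC([O-])(N(C)OC)CC6=CC(=O)OC(C)(C)O6)C[C@@H](O[Si](C)(C)C(C)(C)C)c2c(OCc5ccccc5)cc(OCc5ccccc5)cc2[C@@H]13.[Li+] | intermediate (not isolated)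
22 | keto-dioxinone: 6-(3-aryl-2-oxopropyl)-2,2-dimethyl-4H-1,3-dioxin-4-one, aryl = isoxazoline-bearing ring | C[C@@]1(ON=C3c4c(OCc5ccccc5)cc(OCc5ccccc5)cc4CC(=O)CC6=CC(=O)OC(C)(C)O6)C[C@@H](O[Si](C)(C)C(C)(C)C)c2c(OCc5ccccc5)cc(OCc5ccccc5)cc2[C@@H]13 | intermediate
23 | acylketene from 22 | C[C@@]1(ON=C3c4c(OCc5ccccc5)cc(OCc5ccccc5)cc4CC(=O)CC(=O)C=C=O)C[C@@H](O[Si](C)(C)C(C)(C)C)c2c(OCc5ccccc5)cc(OCc5ccccc5)cc2[C@@H]13 | intermediate (not isolated)
24 | isoxazoline with (4-hydroxy-2-oxo-2H-pyran-6-yl)methyl arm, C1 silyl ether | C[C@@]1(ON=C3c4c(OCc5ccccc5)cc(OCc5ccccc5)cc4Cc6cc(O)cc(=O)o6)C[C@@H](O[Si](C)(C)C(C)(C)C)c2c(OCc5ccccc5)cc(OCc5ccccc5)cc2[C@@H]13 | intermediate (not isolated)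
25 | isoxazoline with (4-benzyloxy-2-oxo-2H-pyran-6-yl)methyl arm, C1 silyl ether | C[C@@]1(ON=C3c4c(OCc5ccccc5)cc(OCc5ccccc5)cc4Cc6cc(OCc5ccccc5)cc(=O)o6)C[C@@H](O[Si](C)(C)C(C)(C)C)c2c(OCc5ccccc5)cc(OCc5ccccc5)cc2[C@@H]13 | intermediate
26 | isoxazoline with benzyloxypyranone arm and free C1 hydroxyl, (1R,3R,4R) | C[C@@]1(ON=C3c4c(OCc5ccccc5)cc(OCc5ccccc5)cc4Cc6cc(OCc5ccccc5)cc(=O)o6)C[C@@H](O)c2c(OCc5ccccc5)cc(OCc5ccccc5)cc2[C@@H]13 | intermediate
27 | β-hydroxy ketimine from N–O cleavage of 26, (1R,3R,4R) | C[C@@]1(O)C[C@@H](O)c2c(OCc3ccccc3)cc(OCc3ccccc3)cc2[C@@H]1C(=N)c1c(OCc2ccccc2)cc(OCc2ccccc2)cc1Cc1cc(OCc2ccccc2)cc(=O)o1 | intermediate (not isolated)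
28 | (1R,3R,4S)-6,8-bis(benzyloxy)-4-{2,4-bis(benzyloxy)-6-[(4-benzyloxy-2-oxo-2H-pyran-6-yl)methyl]benzoyl}-3-methyl-1,2,3,4-tetrahydronaphthalene-1,3-diol | C[C@@]1(O)C[C@@H](O)c2c(OCc3ccccc3)cc(OCc3ccccc3)cc2[C@@H]1C(=O)c1c(OCc2ccccc2)cc(OCc2ccccc2)cc1Cc1cc(OCc2ccccc2)cc(=O)o1 | intermediate
29 | (3R,4S)-6,8-bis(benzyloxy)-4-{2,4-bis(benzyloxy)-6-[(4-benzyloxy-2-oxo-2H-pyran-6-yl)methyl]benzoyl}-3-hydroxy-3-methyl-3,4-dihydronaphthalen-1(2H)-one | C[C@@]1(O)CC(=O)c2c(OCc3ccccc3)cc(OCc3ccccc3)cc2[C@@H]1C(=O)c1c(OCc2ccccc2)cc(OCc2ccccc2)cc1Cc1cc(OCc2ccccc2)cc(=O)o1 | intermediate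
30 | (3R,4S)-4-{2,4-dihydroxy-6-[(4-hydroxy-2-oxo-2H-pyran-6-yl)methyl]benzoyl}-3,6,8-trihydroxy-3-methyl-3,4-dihydronaphthalen-1(2H)-one | C[C@@]1(O)CC(=O)c2c(O)cc(O)cc2[C@@H]1C(=O)c1c(O)cc(O)cc1Cc1cc(O)cc(=O)o1 | target

## Step count and risks

Total step count: 17. Longest linear sequence: 13 steps (steps 1–5 and 10–17, from 1); the dipole branch (steps 6–9) joins at step 10.

Least certain steps:

**Step 10 (key step).** The most likely failures are:
- loss of regiocontrol, with the oxygen terminus going to the benzylic carbon C4, as aryl conjugation favours in unhindered styrenes;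
- incomplete facial discrimination by the remote C1 substituent;
- thermal decay of the dipole (rearrangement to the isocyanate) outrunning a slow addition to a trisubstituted alkene.

The fallback is a hydroxyl-directed cycloaddition in the C1-epimeric series, in which a magnesium alkoxide should both accelerate the addition and deliver the dipole oxygen to the nearer alkene carbon on its own face. It sets out from 4. Methallylboration with the antipodal catalyst (S)-TRIP gives the (S)-homoallylic alcohol F1. Ring-closing metathesis of the free alcohol (catalyst of step 5, toluene) gives the (S)-dihydronaphthalenol F2. Deprotonation with EtMgBr in CH2Cl2 at 0 °C and addition of 16 should give the all-cis hydroxy isoxazoline F3, with the same C3 and C4 configuration as 17. F3 is carried on without a silyl group. Aminolysis as in step 11 gives the Weinreb amide F4, and acylation as in step 12 (one more equivalent of base for the alkoxide) gives the keto-dioxinone F5. Thermolysis followed by benzylation with BnBr/K2CO3 in acetone gives the benzyloxypyranone F6; the Mitsunobu reaction is avoided here because it would engage the free carbinol. Mo(CO)6 as in step 15 gives the diol ketone F7, the C1 epimer of 28. Oxidation as in step 16 erases C1, and the fallback rejoins the route at 29.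

**Step 3.** The most likely failure is low enantioselectivity, because an aldehyde flanked by two ortho substituents fits the catalyst pocket poorly and the uncatalysed background addition then competes. Fallback from 4: addition of 2-methylallylmagnesium chloride (THF, −78 °C) gives the racemic alcohol F8; Dess–Martin oxidation gives the β,γ-unsaturated aryl ketone F9; Corey–Bakshi–Shibata reduction with the (S)-methyl oxazaborolidine and catecholborane (toluene, −78 °C) should return the (R)-alcohol 7. Catecholborane is chosen so that the 1,1-disubstituted alkene is not hydroborated.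

**Step 12.** The most likely failure is proton transfer instead of acylation. Deprotonation of the ArCH2C(=O) position only returns 18, but deprotonation of C4–H of the isoxazoline can open the ring by β-elimination to an unsaturated oxime. The fallback avoids strong base and sets out from 17. LiOH (THF/H2O) gives the carboxylic acid F10. 1-Chloro-N,N,2-trimethylprop-1-en-1-amine (CH2Cl2, 0 °C) gives the acid chloride F11 under neutral conditions. 1-Methoxy-1,3-bis(trimethylsilyloxy)buta-1,3-diene (CH2Cl2, −78 °C → rt, aqueous work-up) gives the methyl 3,5-dioxohexanoate F12. DBU in toluene at 80 °C closes the pyranone to 24, here isolated, which is benzylated as in step 13 to rejoin the route at 25.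

**Step 15.** The most likely failure is stalled hydrolysis of the ketimine 27, whose carbon is shielded by two ortho substituents, or retro-aldol cleavage and dehydration of 28 during prolonged heating. The fallback changes the order and cleaves the N–O bond by hydrogenolysis at room temperature. From 26, Dess–Martin oxidation gives the keto isoxazoline F13, which is handled without base because its C3–O bond is now β to a ketone. H2 over Raney Ni with B(OH)3 in MeOH/THF/H2O at room temperature then gives 29 directly; partial loss of benzyl groups at that point is harmless.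

**Step 17.** The most likely failure is over-reduction (saturation of the pyranone, hydrogenolysis at a benzylic ketone) before the last hindered benzyl ether has gone, or dehydration of the free ketol on the catalyst. The fallback removes the benzyl groups with a Lewis acid while the ketol is still masked. From 26, oxidation gives F13 as above. BCl3 with pentamethylbenzene (CH2Cl2, −78 °C) should strip all five benzyl groups to the pentahydroxy keto isoxazoline F14. Mo(CO)6 in wet acetonitrile then opens the ring and gives 30.

## Further compounds

F1 | step 10 | (S)-1-[2,4-bis(benzyloxy)-6-vinylphenyl]-3-methylbut-3-en-1-ol | CC(=C)C[C@H](O)c1c(C=C)cc(OCc2ccccc2)cc1OCc1ccccc1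
F2 | step 10 | (S)-6,8-bis(benzyloxy)-3-methyl-1,2-dihydronaphthalen-1-ol | CC1=Cc2cc(OCc3ccccc3)cc(OCc3ccccc3)c2[C@@H](O)C1
F3 | step 10 | all-cis hydroxy isoxazoline methyl ester, (1S,3R,4R) | C[C@@]1(ON=C3c4c(OCc5ccccc5)cc(OCc5ccccc5)cc4CC(=O)OC)C[C@H](O)c2c(OCc5ccccc5)cc(OCc5ccccc5)cc2[C@@H]13
F4 | step 10 | Weinreb amide of F3 | C[C@@]1(ON=C3c4c(OCc5ccccc5)cc(OCc5ccccc5)cc4CC(=O)N(C)OC)C[C@H](O)c2c(OCc5ccccc5)cc(OCc5ccccc5)cc2[C@@H]13
F5 | step 10 | keto-dioxinone with free C1 hydroxyl, C1 epimer series | C[C@@]1(ON=C3c4c(OCc5ccccc5)cc(OCc5ccccc5)cc4CC(=O)CC6=CC(=O)OC(C)(C)O6)C[C@H](O)c2c(OCc5ccccc5)cc(OCc5ccccc5)cc2[C@@H]13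
F6 | step 10 | benzyloxypyranone isoxazoline, C1 epimer of 26 | C[C@@]1(ON=C3c4c(OCc5ccccc5)cc(OCc5ccccc5)cc4Cc6cc(OCc5ccccc5)cc(=O)o6)C[C@H](O)c2c(OCc5ccccc5)cc(OCc5ccccc5)cc2[C@@H]13
F7 | step 10 | (1S,3R,4S)-diol ketone, C1 epimer of 28 | C[C@@]1(O)C[C@H](O)c2c(OCc3ccccc3)cc(OCc3ccccc3)cc2[C@@H]1C(=O)c1c(OCc2ccccc2)cc(OCc2ccccc2)cc1Cc1cc(OCc2ccccc2)cc(=O)o1
F8 | step 3 | racemic 1-[2,4-bis(benzyloxy)-6-vinylphenyl]-3-methylbut-3-en-1-ol | CC(=C)CC(O)c1c(C=C)cc(OCc2ccccc2)cc1OCc1ccccc1
F9 | step 3 | 1-[2,4-bis(benzyloxy)-6-vinylphenyl]-3-methylbut-3-en-1-one | CC(=C)CC(=O)c1c(C=C)cc(OCc2ccccc2)cc1OCc1ccccc1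
F10 | step 12 | isoxazoline arylacetic acid from 17 | C[C@@]1(ON=C3c4c(OCc5ccccc5)cc(OCc5ccccc5)cc4CC(=O)O)C[C@@H](O[Si](C)(C)C(C)(C)C)c2c(OCc5ccccc5)cc(OCc5ccccc5)cc2[C@@H]13
F11 | step 12 | isoxazoline arylacetyl chloride | C[C@@]1(ON=C3c4c(OCc5ccccc5)cc(OCc5ccccc5)cc4CC(=O)Cl)C[C@@H](O[Si](C)(C)C(C)(C)C)c2c(OCc5ccccc5)cc(OCc5ccccc5)cc2[C@@H]13
F12 | step 12 | methyl 6-aryl-3,5-dioxohexanoate, aryl = isoxazoline-bearing ring | C[C@@]1(ON=C3c4c(OCc5ccccc5)cc(OCc5ccccc5)cc4CC(=O)CC(=O)CC(=O)OC)C[C@@H](O[Si](C)(C)C(C)(C)C)c2c(OCc5ccccc5)cc(OCc5ccccc5)cc2[C@@H]13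
F13 | step 15 | keto isoxazoline (C1 ketone of 26), (3R,4R) | C[C@@]1(ON=C3c4c(OCc5ccccc5)cc(OCc5ccccc5)cc4Cc6cc(OCc5ccccc5)cc(=O)o6)CC(=O)c2c(OCc5ccccc5)cc(OCc5ccccc5)cc2[C@@H]13
F14 | step 17 | pentahydroxy keto isoxazoline (debenzylated F13) | C[C@@]1(ON=C3c4c(O)cc(O)cc4Cc6cc(O)cc(=O)o6)CC(=O)c2c(O)cc(O)cc2[C@@H]13
A1 | alternative 1 | methyl 2,4-bis(benzyloxy)-6-[2-(2,4-bis(benzyloxy)-6-bromophenyl)-2-oxoethyl]benzoate | COC(=O)c1c(OCc2ccccc2)cc(OCc2ccccc2)cc1CC(=O)c1c(OCc2ccccc2)cc(OCc2ccccc2)cc1Br
A2 | alternative 1 | (R)-2-tert-butyl-6-methyl-4H-1,3-dioxin-4-one | CC1=CC(=O)O[C@H](C(C)(C)C)O1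
A3 | alternative 1 | tricyclic β-keto lactone acetal, enol form | C[C@@]12O[C@@H](C(C)(C)C)OC(=O)C1=C(O)c1c(OCc3ccccc3)cc(OCc3ccccc3)cc1[C@@H]2C(=O)c1c(OCc2ccccc2)cc(OCc2ccccc2)cc1Br
A4 | alternative 2 | (3R,4S)-6,8-bis(benzyloxy)-4-[2-(4-benzyloxy-2-oxo-2H-pyran-6-yl)acetyl]-3-methyl-3-(triethylsilyloxy)-3,4-dihydronaphthalen-1(2H)-one | C[C@@]1(O[Si](CC)(CC)CC)CC(=O)c2c(OCc3ccccc3)cc(OCc3ccccc3)cc2[C@@H]1C(=O)Cc1cc(OCc2ccccc2)cc(=O)o1
A5 | alternative 2 | 3,5-bis(benzyloxy)-2-(trimethylsilyl)phenyl trifluoromethanesulfonate | C[Si](C)(C)c1c(OCc2ccccc2)cc(OCc2ccccc2)cc1OS(=O)(=O)C(F)(F)F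
A6 | alternative 2 | 3,5-bis(benzyloxy)benzyne | C1#CC(OCc2ccccc2)=CC(OCc2ccccc2)=C1
A7 | alternative 2 | fully protected target (C3 triethylsilyl ether, five benzyl ethers) | C[C@@]1(O[Si](CC)(CC)CC)CC(=O)c2c(OCc3ccccc3)cc(OCc3ccccc3)cc2[C@@H]1C(=O)c1c(OCc2ccccc2)cc(OCc2ccccc2)cc1Cc1cc(OCc2ccccc2)cc(=O)o1
A8 | alternative 3 | epoxy dithiane: 2-aryl-1,3-dithiane whose aryl ring carries the CH(2-methyloxiran-2-yl)–CH(OTBS)Ar' chain | C[C@@]1(CO1)[C@H](c1cc(OCc2ccccc2)cc(OCc2ccccc2)c1C1SCCCS1)[C@@H](O[Si](C)(C)C(C)(C)C)c1c(OCc2ccccc2)cc(OCc2ccccc2)cc1CCO[Si](C)(C)C(C)(C)C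
A9 | alternative 3 | tetralin with C1 dithiane and free C3 tertiary alcohol | C[C@@]1(O)CC2(SCCCS2)c2c(OCc3ccccc3)cc(OCc3ccccc3)cc2[C@@H]1[C@@H](O[Si](C)(C)C(C)(C)C)c1c(OCc2ccccc2)cc(OCc2ccccc2)cc1CCO[Si](C)(C)C(C)(C)C
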